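**Retrosynthetic overview**

1. Target 16 ⇐ 15 by one acidic methanolysis (two MOM ethers, one aryl acetate); 15 ⇐ 14 by Eu(III)-catalysed aromatic Claisen rearrangement of the 5-O-prenyl ether, which puts the 1,1-dimethylallyl group on C6, the only free ortho position.
2. 14 ⇐ 5 + 13 by the C2–C1′ disconnection: Rh-catalysed enantioselective 1,4-addition of a catechol-derived arylboronic acid to the γ-pyrone ring of a chromone. This joins the A/C and B halves, sets the only stereocentre (2S) and turns the flat pyranone into the dihydropyranone of the target.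
3. Enabling feature: in the dihydropyranone ring the aryl-bearing C2 is α to the ring oxygen O1 and β to the C4 ketone (O1–C2–C3–C4=O, a β-aryl-β-aryloxy ketone). This is the retron of aryl conjugate addition to C2=C3 of a 4H-chromen-4-one, where C2 is the electrophilic vinylogous-ester carbon.
4. 5 ⇐ 5,7-dihydroxychromone (7-O-acetylation, then Mitsunobu 5-O-prenylation); 13 ⇐ 4-bromocatechol (bis-MOM protection, Br/Li exchange–borylation).
5. Ring order: no ring is built; the benzopyranone (A/C) and catechol (B) rings are bought intact, and the C ring is dearomatised in the key step.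

Key step: step 5

Assumption: 5,7-dihydroxychromone and 4-bromocatechol are taken as catalogue materials; the sense of induction of the (S)-biaryl bisphosphine in step 5 is assigned by analogy with its behaviour on cyclic enones, and the ligand antipode would be used if a model run shows the opposite sense.

**Route**

Step 1
Reactants: 1 5,7-dihydroxychromone; 2 acetic anhydride
Product: 3 7-acetoxy-5-hydroxychromone
Conditions: Ac2O (1.05 equiv), pyridine, 0 °C
Reagents that add atoms: acetic anhydride (2), CC(=O)OC(C)=O
Why: Regioselective O-acylation, since the 7-OH is the more acidic, unhindered phenol while the 5-OH is locked in a hydrogen bond to the C4 carbonyl; the small, electron-withdrawing acetate also makes the pyrone more electrophilic for step 5 and is the 7-substituent under which the later Claisen rearrangement has close precedent.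

Step 2
Reactants: 3 7-acetoxy-5-hydroxychromone; 4 3-methylbut-2-en-1-ol (prenol)
Product: 5 7-acetoxy-5-(3-methylbut-2-enyloxy)chromone
Conditions: PPh3 (1.4 equiv), DIAD (1.4 equiv), THF, 0 °C → rt
Reagents that add atoms: 3-methylbut-2-en-1-ol (4), CC(C)=CCO
Why: Mitsunobu etherification (SN2 at the primary allylic carbon, so the linear prenyl ether is expected) works on hydrogen-bonded 5-hydroxy-4-pyranones and, being base-free, should leave the activated aryl acetate untouched.

Step 3
Reactants: 6 4-bromocatechol; 7 chloromethyl methyl ether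
Product: 8 4-bromo-1,2-bis(methoxymethoxy)benzene
Conditions: MOMCl (2.6 equiv), i-Pr2NEt (3 equiv), CH2Cl2, 0 °C → rt
Reagents that add atoms: chloromethyl methyl ether (7), COCCl
Why: Williamson-type O-alkylation of both phenols with an α-chloro ether gives acetal protecting groups that tolerate the organolithium, Rh(I) and Eu(III) steps and are removed by acid in the last step.

Step 4
Reactants: 8 4-bromo-1,2-bis(methoxymethoxy)benzene; 9 triisopropyl borate; 10 water
Product: 13 [3,4-bis(methoxymethoxy)phenyl]boronic acid, via aryllithium 11 (not isolated), via lithium aryltriisopropoxyborate 12 (not isolated)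
Conditions: n-BuLi (1.05 equiv), THF, −78 °C; B(Oi-Pr)3 (1.5 equiv), −78 °C → rt; sat. aq. NH4Cl
Reagents that add atoms: triisopropyl borate (9), CC(C)OB(OC(C)C)OC(C)C; water (10), O
Why: Bromine–lithium exchange at −78 °C is faster than MOM-directed ortho-lithiation, and trapping the aryllithium with a borate ester followed by hydrolysis is the standard arylboronic acid synthesis.

Step 5
Reactants: 5 7-acetoxy-5-(3-methylbut-2-enyloxy)chromone; 13 [3,4-bis(methoxymethoxy)phenyl]boronic acid
Product: 14 (2S)-7-acetoxy-2-[3,4-bis(methoxymethoxy)phenyl]-5-(3-methylbut-2-enyloxy)chroman-4-one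
Conditions: 13 (2.5 equiv), [Rh(OH)(cod)]2 (2.5 mol %), (S)-MeO-F12-BIPHEP (5.5 mol %), toluene/H2O (10:1), 40–50 °C, argon, no added base
Reagents that add atoms: [3,4-bis(methoxymethoxy)phenyl]boronic acid (13), COCOc1ccc(B(O)O)cc1OCOC
Why: Hayashi–Miyaura reaction on a chromone: transmetalation from boron gives an aryl–Rh(I) bisphosphine species, the chromone binds through C2=C3, syn migratory insertion delivers the aryl group to C2 and forms an oxa-π-allyl rhodium enolate, and protonolysis by water releases the flavanone and regenerates Rh–OH. The closest known reaction type is the Rh/chiral bisphosphine- or Rh/chiral diene-catalysed conjugate arylation of chromones to flavanones. No ring is closed; the flat γ-pyrone ring is dearomatised to the dihydropyranone. The new stereocentre C2 is set by the catalyst alone, through enantioface selection of the C2=C3 bond in the C2-symmetric Rh–bisphosphine pocket, and the (S)-ligand is expected to give 2S by analogy with its sense on cyclic enones. The step needs 1,4- over 1,2-addition, protonation of the rhodium enolate faster than β-aryloxide elimination (ring opening to a chalcone), and arylation only at the pyrone; the substrate secures this by having C2=C3 as its only activated olefin, a 7-acetate that lowers the electron density of the vinylogous ester, a 5-oxygen capped as an ether so that no chelating peri-hydroxy ketone can bind rhodium, and a trisubstituted prenyl olefin that aryl–Rh(I) should not touch. The base-free aqueous hydroxo-rhodium conditions, the electron-poor ligand and the excess of boronic acid (against protodeboronation) are chosen so that the acetate survives and the enolate is protonated quickly.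

Step 6
Reactants: 14 (2S)-7-acetoxy-2-[3,4-bis(methoxymethoxy)phenyl]-5-(3-methylbut-2-enyloxy)chroman-4-one
Product: 15 (2S)-7-acetoxy-2-[3,4-bis(methoxymethoxy)phenyl]-5-hydroxy-6-(2-methylbut-3-en-2-yl)chroman-4-one
Conditions: Eu(fod)3 (10 mol %), CHCl3, 50 °C, monitored and stopped at full conversion of 14
Reagents that add atoms: none
Why: Europium(III)-catalysed aromatic Claisen rearrangement, in which chelation of Eu between the C4 carbonyl and O5 accelerates the [3,3] shift of the prenyl ether to C6 (the only free ortho position) with allyl inversion to the 1,1-dimethylallyl group, and tautomerisation restores the hydrogen-bonded 5-OH; the moderate temperature should stop the sequence before a Cope shift to C8, and C2 is not involved.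

Step 7
Reactants: 15 (2S)-7-acetoxy-2-[3,4-bis(methoxymethoxy)phenyl]-5-hydroxy-6-(2-methylbut-3-en-2-yl)chroman-4-one
Product: 16 (2S)-2-(3,4-dihydroxyphenyl)-5,7-dihydroxy-6-(2-methylbut-3-en-2-yl)chroman-4-one (target)
Conditions: HCl (ca. 2 M, from AcCl in MeOH), MeOH, 40 °C, argon
Reagents that add atoms: none
Why: Acid-catalysed acetal exchange and transesterification in methanol should remove both MOM ethers and the aryl acetate in one operation, under conditions where a monosubstituted alkene is not protonated and the flavanone C2 centre, which is labile mainly towards base (retro-oxa-Michael), should be retained.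

**Compound list**

1 | 5,7-dihydroxy-4H-chromen-4-one (5,7-dihydroxychromone) | O=c1ccoc2cc(O)cc(O)c12 | starting material
2 | acetic anhydride | CC(=O)OC(C)=O | starting material
3 | 7-acetoxy-5-hydroxy-4H-chromen-4-one | O=c1ccoc2cc(OC(C)=O)cc(O)c12 | intermediate
4 | 3-methylbut-2-en-1-ol (prenol) | CC(C)=CCO | starting material
5 | 7-acetoxy-5-(3-methylbut-2-enyloxy)-4H-chromen-4-one | O=c1ccoc2cc(OC(C)=O)cc(OCC=C(C)C)c12 | intermediate
6 | 4-bromobenzene-1,2-diol (4-bromocatechol) | Oc1ccc(Br)cc1O | starting material
7 | chloromethyl methyl ether | COCCl | starting material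
8 | 4-bromo-1,2-bis(methoxymethoxy)benzene | COCOc1ccc(Br)cc1OCOC | intermediate
9 | triisopropyl borate | CC(C)OB(OC(C)C)OC(C)C | starting material
10 | water | O | starting material
11 | [3,4-bis(methoxymethoxy)phenyl]lithium | [Li]c1ccc(OCOC)c(OCOC)c1 | intermediate
12 | lithium [3,4-bis(methoxymethoxy)phenyl]tri(propan-2-yloxy)borate | [Li+].COCOc1ccc([B-](OC(C)C)(OC(C)C)OC(C)C)cc1OCOC | intermediate
13 | [3,4-bis(methoxymethoxy)phenyl]boronic acid | COCOc1ccc(B(O)O)cc1OCOC | intermediate
14 | (2S)-7-acetoxy-2-[3,4-bis(methoxymethoxy)phenyl]-5-(3-methylbut-2-enyloxy)chroman-4-one | CC(C)=CCOc1cc(OC(C)=O)cc2c1C(=O)C[C@@H](c1ccc(OCOC)c(OCOC)c1)O2 | intermediate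
15 | (2S)-7-acetoxy-2-[3,4-bis(methoxymethoxy)phenyl]-5-hydroxy-6-(2-methylbut-3-en-2-yl)chroman-4-one | C=CC(C)(C)c1c(OC(C)=O)cc2c(c1O)C(=O)C[C@@H](c1ccc(OCOC)c(OCOC)c1)O2 | intermediate
16 | (2S)-2-(3,4-dihydroxyphenyl)-5,7-dihydroxy-6-(2-methylbut-3-en-2-yl)chroman-4-one | C=CC(C)(C)c1c(O)cc2c(c1O)C(=O)C[C@@H](c1ccc(O)c(O)c1)O2 | target

**Step count and risks**

Total step count: 7. Longest linear sequence: 5 steps (steps 1, 2, 5, 6, 7 from 5,7-dihydroxychromone; the boronic acid branch, steps 3 and 4, joins at step 5).

Steps most likely to fail: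

1. Step 5 (key step). Insertion into the still electron-rich 5,7-dioxygenated chromone may be slower than protodeboronation of the electron-rich boronic acid, the rhodium enolate may ring-open by β-aryloxide elimination, the acetate may hydrolyse, or enantioface discrimination may be insufficient. Fallback, setting out from 5 and 13 and returning at 14: the fragments are joined without asymmetric induction using the more active diene–rhodium catalyst alone ([Rh(OH)(cod)]2, dioxane/H2O, 50 °C) to give racemic 7-acetoxy-2-[3,4-bis(methoxymethoxy)phenyl]-5-(3-methylbut-2-enyloxy)chroman-4-one F1. F1 is then resolved by asymmetric transfer hydrogenation under kinetic-resolution conditions (RuCl[(R,R)-TsDPEN](p-cymene), HCO2H/Et3N, EtOAc, rt, run to just over half conversion). By the acetophenone model this catalyst should give 4R carbinols, so it should consume the 2R ketone as the cis-(2R,4R)-flavan-4-ol F2, which is removed by chromatography to leave (2S)-14.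

2. Step 6. The first-formed C6 product may re-enter the dienone manifold and migrate on by a Cope shift to C8 as a normal prenyl group, the catalyst may be sequestered by the bis-MOM catechol, or prolonged Lewis-acid heating may open the pyranone ring and erode C2. Fallback, setting out from 5 and returning at 16: the rearrangement is moved ahead of the arylation and run thermally with acylative trapping (Ac2O, NaOAc, N,N-diethylaniline, 170–180 °C). The phenol is acetylated as it forms and cannot return to the dienone, giving 5,7-diacetoxy-6-(2-methylbut-3-en-2-yl)-4H-chromen-4-one F3; there is no stereocentre to lose and regioisomers are removed on an achiral intermediate. F3, now a more electrophilic diacetate, is arylated with 13 under the step 5 conditions to give (2S)-5,7-diacetoxy-2-[3,4-bis(methoxymethoxy)phenyl]-6-(2-methylbut-3-en-2-yl)chroman-4-one F4, and the step 7 conditions convert F4 into 16.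

3. Step 7. Acid may promote addition of a flanking phenol to the 1,1-dimethylallyl olefin (dihydrofuran formation), cleavage may be incomplete and need forcing, or acid may open the pyranone ring. Fallback, setting out from 6 and returning at 16: the catechol is carried as silyl ethers so that no protic acid is needed at the end. Compound 6 is silylated (TBSCl, imidazole, DMF) to 4-bromo-1,2-bis(tert-butyldimethylsilyloxy)benzene F5, which is converted as in step 4 into [3,4-bis(tert-butyldimethylsilyloxy)phenyl]boronic acid F6. Coupling of F6 with 5 under the base-free step 5 conditions gives (2S)-7-acetoxy-2-[3,4-bis(tert-butyldimethylsilyloxy)phenyl]-5-(3-methylbut-2-enyloxy)chroman-4-one F7, and the step 6 conditions give (2S)-7-acetoxy-2-[3,4-bis(tert-butyldimethylsilyloxy)phenyl]-5-hydroxy-6-(2-methylbut-3-en-2-yl)chroman-4-one F8. Neutral deacetylation (NH4OAc, MeOH/H2O, rt) gives (2S)-2-[3,4-bis(tert-butyldimethylsilyloxy)phenyl]-5,7-dihydroxy-6-(2-methylbut-3-en-2-yl)chroman-4-one F9, and KHF2 in MeOH at rt removes the two aryl silyl ethers to give 16.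

**Further compounds**

F1 | step 5 | racemic 7-acetoxy-2-[3,4-bis(methoxymethoxy)phenyl]-5-(3-methylbut-2-enyloxy)chroman-4-one | CC(C)=CCOc1cc(OC(C)=O)cc2c1C(=O)CC(c1ccc(OCOC)c(OCOC)c1)O2
F2 | step 5 | (2R,4R)-7-acetoxy-2-[3,4-bis(methoxymethoxy)phenyl]-5-(3-methylbut-2-enyloxy)chroman-4-ol | CC(C)=CCOc1cc(OC(C)=O)cc2c1[C@H](O)C[C@H](c1ccc(OCOC)c(OCOC)c1)O2
F3 | step 6 | 5,7-diacetoxy-6-(2-methylbut-3-en-2-yl)-4H-chromen-4-one | C=CC(C)(C)c1c(OC(C)=O)cc2occc(=O)c2c1OC(C)=O
F4 | step 6 | (2S)-5,7-diacetoxy-2-[3,4-bis(methoxymethoxy)phenyl]-6-(2-methylbut-3-en-2-yl)chroman-4-one | C=CC(C)(C)c1c(OC(C)=O)cc2c(c1OC(C)=O)C(=O)C[C@@H](c1ccc(OCOC)c(OCOC)c1)O2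
F5 | step 7 | 4-bromo-1,2-bis(tert-butyldimethylsilyloxy)benzene | CC(C)(C)[Si](C)(C)Oc1ccc(Br)cc1O[Si](C)(C)C(C)(C)C
F6 | step 7 | [3,4-bis(tert-butyldimethylsilyloxy)phenyl]boronic acid | CC(C)(C)[Si](C)(C)Oc1ccc(B(O)O)cc1O[Si](C)(C)C(C)(C)C
F7 | step 7 | (2S)-7-acetoxy-2-[3,4-bis(tert-butyldimethylsilyloxy)phenyl]-5-(3-methylbut-2-enyloxy)chroman-4-one | CC(C)=CCOc1cc(OC(C)=O)cc2c1C(=O)C[C@@H](c1ccc(O[Si](C)(C)C(C)(C)C)c(O[Si](C)(C)C(C)(C)C)c1)O2
F8 | step 7 | (2S)-7-acetoxy-2-[3,4-bis(tert-butyldimethylsilyloxy)phenyl]-5-hydroxy-6-(2-methylbut-3-en-2-yl)chroman-4-one | C=CC(C)(C)c1c(OC(C)=O)cc2c(c1O)C(=O)C[C@@H](c1ccc(O[Si](C)(C)C(C)(C)C)c(O[Si](C)(C)C(C)(C)C)c1)O2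
F9 | step 7 | (2S)-2-[3,4-bis(tert-butyldimethylsilyloxy)phenyl]-5,7-dihydroxy-6-(2-methylbut-3-en-2-yl)chroman-4-one | C=CC(C)(C)c1c(O)cc2c(c1O)C(=O)C[C@@H](c1ccc(O[Si](C)(C)C(C)(C)C)c(O[Si](C)(C)C(C)(C)C)c1)O2
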